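Ring C is disconnected at O1–C2 and C3–C4. This leaves a salicyloyl unit (the C4 carbonyl and O1, both attached to ring A) and a C2–C3 unit that carries the ring B aryl group on C2 and the prenyl group on C3: a salicylaldehyde and an unsymmetrical aryl alkyl alkyne. One rhodium-catalysed oxidative annulation through the formyl C–H bond forms both bonds and closes the pyranone. Its precursors are a 2-hydroxy-4-methoxybenzaldehyde with a MOM ether at C6 and a bis-MOM-protected aryl alkyne whose second alkyne carbon bears the prenyl group (a skipped enyne). Every phenol of the target leaves the annulation as a MOM ether, so one mild acidic step finishes the synthesis.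

Key step: step 8

Remark: the target has no stereogenic element; the 5-oxygen of ring A is carried through the annulation as a MOM ether, not a methyl ether, so that no Lewis-acid demethylation is needed once the acid-sensitive prenyl group is in place.

Step 1
Reactants: 1 2-methoxyhydroquinone (2-methoxybenzene-1,4-diol)
Product: 2 2-methoxy-1,4-bis(methoxymethoxy)benzene
Conditions: MOMCl (2.6 equiv), i-Pr2NEt (3.5 equiv), CH2Cl2, 0 °C to rt, argon
Reagents that add atoms: chloromethyl methyl ether (MOMCl), COCCl
Why: Double O-alkylation of the phenols with the highly electrophilic α-chloro ether under amine base (Williamson-type ether synthesis) should be clean, and working under argon keeps the hydroquinone from oxidising to the quinone before it is capped.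

Step 2
Reactants: 2 2-methoxy-1,4-bis(methoxymethoxy)benzene
Product: 3 1-iodo-4-methoxy-2,5-bis(methoxymethoxy)benzene
Conditions: NIS (1.05 equiv), MeCN, 0 °C to rt, dark
Reagents that add atoms: N-iodosuccinimide (NIS), O=C1CCC(=O)N1I
Why: Electrophilic aromatic iodination should go to the one ring position that is para to the methoxy group and ortho to a MOM ether without being flanked by two substituents, and the acid-free medium leaves the acetals intact.

Step 3
Reactants: 3 1-iodo-4-methoxy-2,5-bis(methoxymethoxy)benzene; 4 trimethylsilylacetylene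
Product: 5 trimethyl{[4-methoxy-2,5-bis(methoxymethoxy)phenyl]ethynyl}silane
Conditions: PdCl2(PPh3)2 (2 mol %), CuI (4 mol %), Et3N/THF 1:1, rt to 40 °C, argon
Reagents that add atoms: none
Why: Sonogashira coupling, in which the aryl iodide adds oxidatively to zerovalent palladium near room temperature despite the electron-rich ring and the silyl cap on the alkyne rules out double arylation.

Step 4
Reactants: 5 trimethyl{[4-methoxy-2,5-bis(methoxymethoxy)phenyl]ethynyl}silane
Product: 6 1-ethynyl-4-methoxy-2,5-bis(methoxymethoxy)benzene
Conditions: K2CO3 (0.2 equiv), MeOH/THF, rt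
Reagents that add atoms: none
Why: Methoxide-mediated protodesilylation of the alkynylsilane is fast at room temperature, and MOM acetals and aryl methyl ethers are inert to base.

Step 5
Reactants: 6 1-ethynyl-4-methoxy-2,5-bis(methoxymethoxy)benzene; 7 prenyl bromide (1-bromo-3-methylbut-2-ene)
Product: 8 1-methoxy-2,5-bis(methoxymethoxy)-4-(5-methylhex-4-en-1-yn-1-yl)benzene
Conditions: CuI (10 mol %), n-Bu4NI (10 mol %), K2CO3 (1.5 equiv), degassed DMF, rt, argon
Reagents that add atoms: none
Why: Copper-catalysed coupling of a terminal alkyne with an allylic halide, in which the copper acetylide formed with carbonate displaces bromide at the unhindered primary carbon (SN2, not SN2') to give the linear prenyl alkyne, while carbonate at room temperature is too weak a base to move the skipped enyne into conjugation.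

Step 6
Reactants: 9 2-hydroxy-4,6-dimethoxybenzaldehyde
Product: 10 2,6-dihydroxy-4-methoxybenzaldehyde
Conditions: AlCl3 (3 equiv), CH2Cl2, 0 °C to rt; then 1 M HCl aq
Reagents that add atoms: none
Why: Chelation-directed Lewis-acid ether cleavage, in which aluminium held between the formyl oxygen and the ortho methoxy oxygen activates that methyl group for attack by chloride, whereas the para methoxy group cannot chelate and is deactivated as a vinylogous ester oxygen, so it should survive.

Step 7
Reactants: 10 2,6-dihydroxy-4-methoxybenzaldehyde
Product: 11 2-hydroxy-4-methoxy-6-(methoxymethoxy)benzaldehyde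
Conditions: MOMCl (1.05 equiv), i-Pr2NEt (1.5 equiv), CH2Cl2, 0 °C
Reagents that add atoms: chloromethyl methyl ether (MOMCl), COCCl
Why: O-Alkylation with MOMCl should stop at the mono-ether, because the two phenols of 10 are equivalent and, once one is capped, the other is tied up in a strong hydrogen bond to the formyl oxygen and is far less nucleophilic.

Step 8
Reactants: 11 2-hydroxy-4-methoxy-6-(methoxymethoxy)benzaldehyde; 8 1-methoxy-2,5-bis(methoxymethoxy)-4-(5-methylhex-4-en-1-yn-1-yl)benzene
Product: 12 7-methoxy-5-(methoxymethoxy)-2-[4-methoxy-2,5-bis(methoxymethoxy)phenyl]-3-(3-methylbut-2-en-1-yl)-4H-chromen-4-one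
Conditions: [Cp*RhCl2]2 (2.5 mol %), Cu(OAc)2 (2.2 equiv), NaOAc (1 equiv), o-xylene, 110 °C, N2
Reagents that add atoms: none
Why: Acetate exchange puts the phenoxide of 11 on Cp*Rh, from where the formyl C–H bond is cleaved by acetate-assisted metalation to a five-membered acyl rhodacycle; alkyne 8 inserts into the Rh–acyl bond to a seven-membered oxarhodacycle, C–O reductive elimination releases 12 and monovalent rhodium, and two equivalents of Cu(OAc)2 return it to trivalent rhodium. The closest known reaction type is the rhodium-catalysed oxidative coupling of salicylaldehydes with internal alkynes to 2,3-disubstituted chromones. Ring C closes as a formal [4+2] annulation, C3–C4 by migratory insertion and O1–C2 by reductive elimination at the alkenyl carbon, with no stereocenter formed. The step needs one orientation of insertion, aryl carbon on rhodium and CH2-bearing carbon on the acyl group, which aryl alkyl alkynes give because the aryl group stabilises the adjacent Rh–C bond, and here the ortho MOM oxygen can add a chelate. It also needs the skipped enyne to stay out of conjugation and the MOM acetals to survive, which the weakly basic, acetate-buffered medium should secure.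

Step 9
Reactants: 12 7-methoxy-5-(methoxymethoxy)-2-[4-methoxy-2,5-bis(methoxymethoxy)phenyl]-3-(3-methylbut-2-en-1-yl)-4H-chromen-4-one
Product: 13 artoindonesianin Q, 2-(2,5-dihydroxy-4-methoxyphenyl)-5-hydroxy-7-methoxy-3-(3-methylbut-2-en-1-yl)-4H-chromen-4-one
Conditions: 3 M HCl aq (6 equiv), degassed MeOH/THF 3:1, 40 °C, argon
Reagents that add atoms: none
Why: Acid-catalysed acetal exchange with methanol removes all three MOM groups as dimethoxymethane, the peri 5-O-MOM group fastest, while aryl methyl ethers are inert and the trisubstituted prenyl alkene is not protonated by dilute acid at this temperature, and degassing protects the liberated hydroquinone from air oxidation.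

Compound list
1 | 2-methoxyhydroquinone (2-methoxybenzene-1,4-diol) | COc1cc(O)ccc1O | starting material
2 | 2-methoxy-1,4-bis(methoxymethoxy)benzene | COCOc1ccc(OCOC)c(OC)c1 | intermediate
3 | 1-iodo-4-methoxy-2,5-bis(methoxymethoxy)benzene | COCOc1cc(OC)c(OCOC)cc1I | intermediate
4 | trimethylsilylacetylene (ethynyltrimethylsilane) | C#C[Si](C)(C)C | starting material
5 | trimethyl{[4-methoxy-2,5-bis(methoxymethoxy)phenyl]ethynyl}silane | COCOc1cc(OC)c(OCOC)cc1C#C[Si](C)(C)C | intermediate
6 | 1-ethynyl-4-methoxy-2,5-bis(methoxymethoxy)benzene | COCOc1cc(OC)c(OCOC)cc1C#C | intermediate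
7 | prenyl bromide (1-bromo-3-methylbut-2-ene) | CC(C)=CCBr | starting material
8 | 1-methoxy-2,5-bis(methoxymethoxy)-4-(5-methylhex-4-en-1-yn-1-yl)benzene | CC(C)=CCC#Cc1cc(OCOC)c(OC)cc1OCOC | intermediate
9 | 2-hydroxy-4,6-dimethoxybenzaldehyde | COc1cc(O)c(C=O)c(OC)c1 | starting material
10 | 2,6-dihydroxy-4-methoxybenzaldehyde | COc1cc(O)c(C=O)c(O)c1 | intermediate
11 | 2-hydroxy-4-methoxy-6-(methoxymethoxy)benzaldehyde | COCOc1cc(OC)cc(O)c1C=O | intermediate
12 | 7-methoxy-5-(methoxymethoxy)-2-[4-methoxy-2,5-bis(methoxymethoxy)phenyl]-3-(3-methylbut-2-en-1-yl)-4H-chromen-4-one | COCOc1cc(OC)cc2oc(-c3cc(OCOC)c(OC)cc3OCOC)c(CC=C(C)C)c(=O)c12 | intermediate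
13 | artoindonesianin Q, 2-(2,5-dihydroxy-4-methoxyphenyl)-5-hydroxy-7-methoxy-3-(3-methylbut-2-en-1-yl)-4H-chromen-4-one | COc1cc(O)c2c(=O)c(CC=C(C)C)c(-c3cc(O)c(OC)cc3O)oc2c1 | target

Total step count: 9 (steps 1–5 to the alkyne, steps 6–7 to the aldehyde, steps 8–9 after convergence).
Longest linear sequence: 7 steps (steps 1, 2, 3, 4, 5, 8, 9).

Steps most likely to fail

Step 8. The annulation may suffer from insertion in the reverse orientation, from decarbonylation of the acyl rhodium intermediate before the alkyne inserts, from slow insertion of two doubly ortho-substituted partners, or from loss of the ortho MOM group followed by metal-mediated cyclisation of the freed alkynylphenol. The fallback sets out from 11 and 6 and comes back at 12, building ring C by stepwise ionic chemistry. The phenol of 11 is deprotonated with NaH, and the lithium acetylide of 6 (n-BuLi, THF, −78 °C) is added to the aldehyde to give racemic 1-[2-hydroxy-4-methoxy-6-(methoxymethoxy)phenyl]-3-[4-methoxy-2,5-bis(methoxymethoxy)phenyl]prop-2-yn-1-ol F1. MnO2 in CH2Cl2 should oxidise this benzylic propargylic alcohol to 1-[2-hydroxy-4-methoxy-6-(methoxymethoxy)phenyl]-3-[4-methoxy-2,5-bis(methoxymethoxy)phenyl]prop-2-yn-1-one F2. Et2NH in EtOH should then close the pyranone by 6-endo oxa-Michael addition through the β-amino enone, giving 7-methoxy-5-(methoxymethoxy)-2-[4-methoxy-2,5-bis(methoxymethoxy)phenyl]-4H-chromen-4-one F3. Finally, C3 lithiation with LiN(i-Pr)2 in THF at −78 °C and alkylation of the 3-lithioflavone with 7 at its primary carbon should give 12.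

Step 5. The allylation may go astray through attack at the tertiary allylic terminus (SN2', giving the 1,1-dimethylallyl isomer), through oxidative dimerisation of the terminal alkyne, or through base-induced migration of the skipped enyne into conjugation. The fallback sets out from 3 and 7 and comes back at 8, forming the aryl–alkyne bond last, not the alkyne–CH2 bond. HC≡CMgBr is coupled with 7 under catalytic CuBr·SMe2 in THF to give 5-methylhex-4-en-1-yne F4, a volatile liquid whose isomeric purity can be settled by distillation. F4 is then joined to aryl iodide 3 under the Sonogashira conditions of step 3 to give 8, which bypasses steps 3 to 5.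

Step 6. The ether cleavage may stall after the first chelate has formed or run on to the para methoxy group. The fallback sets out from 9 and comes back at 13, moving the demethylation to the end. Aldehyde 9 is taken unchanged into the annulation with 8 under the conditions of step 8 to give 5,7-dimethoxy-2-[4-methoxy-2,5-bis(methoxymethoxy)phenyl]-3-(3-methylbut-2-en-1-yl)-4H-chromen-4-one F5. MgI2·OEt2 in toluene/THF at 60–80 °C should then cleave only the C5 methyl ether, which chelates magnesium together with the C4 carbonyl, under non-protic conditions that a prenyl group tolerates. This gives 5-hydroxy-7-methoxy-2-[4-methoxy-2,5-bis(methoxymethoxy)phenyl]-3-(3-methylbut-2-en-1-yl)-4H-chromen-4-one F6. Acidic methanol as in step 9 removes the two MOM groups to give 13.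

Further compounds
F1 | step 8 | 1-[2-hydroxy-4-methoxy-6-(methoxymethoxy)phenyl]-3-[4-methoxy-2,5-bis(methoxymethoxy)phenyl]prop-2-yn-1-ol (racemic) | COCOc1cc(OC)cc(O)c1C(O)C#Cc1cc(OCOC)c(OC)cc1OCOC
F2 | step 8 | 1-[2-hydroxy-4-methoxy-6-(methoxymethoxy)phenyl]-3-[4-methoxy-2,5-bis(methoxymethoxy)phenyl]prop-2-yn-1-one | COCOc1cc(OC)cc(O)c1C(=O)C#Cc1cc(OCOC)c(OC)cc1OCOC
F3 | step 8 | 7-methoxy-5-(methoxymethoxy)-2-[4-methoxy-2,5-bis(methoxymethoxy)phenyl]-4H-chromen-4-one | COCOc1cc(OC)cc2oc(-c3cc(OCOC)c(OC)cc3OCOC)cc(=O)c12
F4 | step 5 | 5-methylhex-4-en-1-yne | C#CCC=C(C)C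
F5 | step 6 | 5,7-dimethoxy-2-[4-methoxy-2,5-bis(methoxymethoxy)phenyl]-3-(3-methylbut-2-en-1-yl)-4H-chromen-4-one | COc1cc(OC)c2c(=O)c(CC=C(C)C)c(-c3cc(OCOC)c(OC)cc3OCOC)oc2c1
F6 | step 6 | 5-hydroxy-7-methoxy-2-[4-methoxy-2,5-bis(methoxymethoxy)phenyl]-3-(3-methylbut-2-en-1-yl)-4H-chromen-4-one | COc1cc(O)c2c(=O)c(CC=C(C)C)c(-c3cc(OCOC)c(OC)cc3OCOC)oc2c1
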